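| flask | starting material | reagent in the second phase | remark | time | volume of the second phase over the first |
|---|---|---|---|---|---|
| Tuesday's | 32 mM | 1.2 equiv | run made earlier |  |  |
| Wednesday's | 32 mM | 5 equiv | run made earlier |  |  |
| Monday's | 64 mM | 2.5 equiv | run made earlier |  |  |
| flask | 32 mM | 2.50 equiv |  | 4.0 h | 2.0 |

| run | time / h | target / % | starting material / % |
|---|---|---|---|
| Tuesday's | 1.00 | 1.7 | 98.5 |
| Tuesday's | 2.00 | 3.6 | 96.3 |
| Tuesday's | 3.00 | 5.8 | 94.0 |
| Tuesday's | 4.00 | 7.3 | 91.3 |
| Tuesday's | 5.00 | 10.1 | 90.5 |
| Wednesday's | 0.417 | 1.2 | 97.7 |
| Wednesday's | 1.33 | 9.0 | 90.8 |
| Wednesday's | 2.00 | 14.1 | 85.3 |
| Wednesday's | 3.00 | 20.5 | 77.4 |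
| Wednesday's | 5.00 | 31.4 | 65.1 |
| Monday's | 0.417 | 2.2 | 98.6 |
| Monday's | 1.33 | 8.9 | 91.0 |
| Monday's | 2.00 | 13.2 | 85.8 |
| Monday's | 3.00 | 19.9 | 79.1 |
| Monday's | 5.00 | 30.3 | 67.2 |

(each reading ± 0.5 percentage points)

- in the second phase: reagent in the second phase; everything else is in the first
- charges count per volume of the first phase; a concentration in a rate is the amount of a species over the volume of its own phase; every rate counts per litre of the first phase
- steps thought possible: reagent in the reaction phase <-> reagent in the second phase; starting material + reagent in the reaction phase -> target; reagent in the reaction phase + target -> over-reacted product; reagent in the reaction phase -> decomposed reagent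
- the earlier runs hold the two phases in the same ratio of volumes as the flask asked about

- south-west: doubling the amount of reagent in the second phase, all else as stated
- north-west: doubling the transfer coefficient of the reagent in the second phase, all else as stated

- amount of target at 4.0 h, in percent of the starting material charged
- the change that raises the amount of target at 4.0 h, in percent of the starting material charged most ("none" if none brings more than 2 percentage points) (south-west / north-west / none)
- amount of target at 4.0 h, in percent of the starting material charged, after north-west

160 mM of reagent in the second phase per litre of first phase stood in Wednesday's run, and Monday's run had the same load. The 67.2% of starting material read in Monday's run and the 65.1% read in Wednesday's run at 5.00 h are close, although Monday's run charged twice the starting material. The loss therefore looks pseudo-first-order in starting material. But Tuesday's run, with a smaller load, read 90.5% at the same time, so the reagent counts. On logarithmic axes, the natural logarithm of charged over left starting material, plotted against the load, has the slope 1.02 between the last readings of Tuesday's and Wednesday's runs, which reads as first order in reagent charged.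

So one number can carry over: Wednesday's run reads 0.537 /M/h as the load-specific constant, the natural logarithm of charged over left starting material, per hour and per molar of reagent charged. For the flask, with 80.0 mM of load, my own reckoning gives a loss of starting material of 15.8% at 4.0 h.

The forecast's target is lower than that loss: 15%, with south-west as the best change and 15.5% after north-west, since, in its words, “Doubling the transfer coefficient only shortens the lag”.

The flask gives 15.0% of target, south-west is best with a gain of 11 percentage points against 0.99 points for north-west, and north-west gives 16.0%.

    reagent in the reaction phase ⇌ reagent in the second phase, rate k1*([reagent in the reaction phase] - [reagent in the second phase]/K1) per volume of the first phase (partition coefficient = 4.60, kL = 2.50 /h)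
    starting material + reagent in the reaction phase → target (k = 6.60 /M/h)
    reagent in the reaction phase + target → over-reacted product (k = 3.60 /M/h)
    reagent in the reaction phase → decomposed reagent (k = 0.0100 /h)

At 4.00 h the flask's second phase still holds 84.6% of its own charge of reagent. The neighbour flask with 19 mM of starting material and the same equivalents has a reckoned loss, from the constant, of 9.69%, and it stands at 90.0% of starting material left and 9.70% of target.

(Readings and results stem from a simulated flask with constants of no real substance, and the scatter is random.)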